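**Retrosynthetic overview**

1. Target ⇒ open ring B at C7–C8: a CH2CHO arm on C10 and a prenyl group on C5 are joined by an acyl-radical 6-exo-trig hydroacylation, which makes the ring bond, the C8 ketone and the isopropyl group in one radical step (last step).
2. Aldehyde ⇒ terminal alkyne (anti-Markovnikov hydration); the ethynyl group on C10 is the masked arm and, being small and axial, lets the ring A stereocentres be set by conformational control.
3. C4 acetate and C3 angelate ⇒ C4 ketone: methyl addition with in situ acetylation (C4), and SN2 displacement of an axial α-bromide by angelate (C3).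
4. Ring A ketone ⇒ 3-methylcyclohex-2-enone + trimethylsilylacetylene + prenyl bromide: catalytic asymmetric conjugate alkynylation (C10), then enolate prenylation and equilibration (C5).
5. Ring order: ring A is bought as the enone; ring B is closed last by the radical step.

Assumption: the SMILES is taken literally, i.e. a cis-fused (5βH, 10β-methyl) eudesmane with 3α-angeloyloxy, 4α-acetoxy and 7β-isopropyl groups, (3R,4S,5S,7R,10R) in eudesmane numbering, which is used for atom labels throughout.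

**Route**

Step 1
Reactants: 1 3-methylcyclohex-2-en-1-one; 2 ethynyl(trimethyl)silane; 3 1-bromo-3-methylbut-2-ene
Product: 8 (2S,3S)-3-methyl-2-(3-methylbut-2-en-1-yl)-3-[(trimethylsilyl)ethynyl]cyclohexan-1-one, via alkynylalane 4 (not isolated), via aluminium enolate 5 (not isolated), via lithium aluminate enolate 6 (not isolated), via kinetic C5 epimer 7 (not isolated)
Conditions: 2, i-Bu2AlH, Et3N (5 mol%), hexanes, 0 → 50 °C; then 1, Cu(OTf)2 (5 mol%), chiral sulfonate-bearing imidazolinium salt (NHC precursor, 6 mol%), THF, −30 °C; then MeLi, 3, DMPU, −78 → 0 °C; aqueous work-up; then DBU (1 equiv), MeCN, 60 °C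
Reagents that add atoms: none
Why: Copper–NHC-catalysed enantioselective conjugate alkynylation with the alkynylalane sets the C10 quaternary centre (ligand enantiomer chosen for S), the regiodefined enolate is C-prenylated at C5 after conversion to the more nucleophilic aluminate, and DBU equilibrates the epimerisable C5 centre towards the chair with equatorial prenyl and axial alkynyl (A-values about 0.4 for alkynyl against 1.7 kcal/mol for methyl), i.e. prenyl cis to the alkyne, expected only about 4:1 with the minor epimer separated and recycled.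

Step 2
Reactants: 8 (2S,3S)-3-methyl-2-(3-methylbut-2-en-1-yl)-3-[(trimethylsilyl)ethynyl]cyclohexan-1-one
Product: 10 (2S,3S,6S)-6-bromo-3-methyl-2-(3-methylbut-2-en-1-yl)-3-[(trimethylsilyl)ethynyl]cyclohexan-1-one, via lithium enolate 9 (not isolated)
Conditions: LiN(SiMe3)2, THF, −78 °C; then N-bromosuccinimide, −78 °C; H2O quench
Reagents that add atoms: N-bromosuccinimide, O=C1CCC(=O)N1Br
Why: Kinetic deprotonation takes the unhindered C3 methylene rather than the C5 methine next to the quaternary carbon, and electrophilic bromination of the enolate by axial attack gives the axial 3β-bromide, which is also the thermodynamically preferred α-bromoketone epimer.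

Step 3
Reactants: 10 (2S,3S,6S)-6-bromo-3-methyl-2-(3-methylbut-2-en-1-yl)-3-[(trimethylsilyl)ethynyl]cyclohexan-1-one; 11 (2Z)-2-methylbut-2-enoic acid (angelic acid)
Product: 13 (1R,3S,4S)-4-methyl-3-(3-methylbut-2-en-1-yl)-2-oxo-4-[(trimethylsilyl)ethynyl]cyclohexyl (2Z)-2-methylbut-2-enoate, via cesium angelate 12 (not isolated)
Conditions: 11, Cs2CO3, 4 Å molecular sieves, DMF, 0 → 23 °C
Reagents that add atoms: none
Why: SN2 displacement of the axial α-bromoketone by the carboxylate inverts C3 to the equatorial 3α-ester, and because the ester is made by O-alkylation of the acid salt the Z (angelate) geometry is not put at risk.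

Step 4
Reactants: 13 (1R,3S,4S)-4-methyl-3-(3-methylbut-2-en-1-yl)-2-oxo-4-[(trimethylsilyl)ethynyl]cyclohexyl (2Z)-2-methylbut-2-enoate
Product: 15 (1R,2S,3S,4S)-2-acetoxy-2,4-dimethyl-3-(3-methylbut-2-en-1-yl)-4-[(trimethylsilyl)ethynyl]cyclohexyl (2Z)-2-methylbut-2-enoate, via dichlorocerium alkoxide 14 (not isolated)
Conditions: MeLi, CeCl3, THF, −78 °C; then Ac2O, DMAP (cat.), −78 → 0 °C
Reagents that add atoms: methyllithium, [Li]C; acetic anhydride, CC(=O)OC(C)=O
Why: Organocerium 1,2-addition (non-basic and ketone-selective over the ester) attacks the C4 carbonyl along the equatorial β trajectory because the axial alkynyl group on C10 blocks the axial α approach, giving the axial 4α-alkoxide with equatorial methyl, which is trapped in situ as the acetate before the neighbouring angelate can migrate.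

Step 5
Reactants: 15 (1R,2S,3S,4S)-2-acetoxy-2,4-dimethyl-3-(3-methylbut-2-en-1-yl)-4-[(trimethylsilyl)ethynyl]cyclohexyl (2Z)-2-methylbut-2-enoate
Product: 16 (1R,2S,3S,4S)-2-acetoxy-4-ethynyl-2,4-dimethyl-3-(3-methylbut-2-en-1-yl)cyclohexyl (2Z)-2-methylbut-2-enoate
Conditions: n-Bu4NF, AcOH (1:1), THF, 0 °C
Reagents that add atoms: none
Why: Fluoride-mediated protodesilylation of the C(sp)–Si bond, buffered with acetic acid so that neither ester is cleaved or shifted, touches no stereocentre.

Step 6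
Reactants: 16 (1R,2S,3S,4S)-2-acetoxy-4-ethynyl-2,4-dimethyl-3-(3-methylbut-2-en-1-yl)cyclohexyl (2Z)-2-methylbut-2-enoate
Product: 17 (1R,2S,3S,4R)-2-acetoxy-2,4-dimethyl-3-(3-methylbut-2-en-1-yl)-4-(2-oxoethyl)cyclohexyl (2Z)-2-methylbut-2-enoate
Conditions: [CpRu(MeCN)3]PF6 (5 mol%), 5,5′-bis(trifluoromethyl)-2,2′-bipyridine (5 mol%), H2O, NMP, 25 °C
Reagents that add atoms: water, O
Why: Ruthenium-catalysed anti-Markovnikov hydration of the terminal alkyne (vinylidene pathway) gives the CH2CHO arm directly and leaves the trisubstituted alkenes, both esters and all stereocentres untouched.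

Step 7
Reactants: 17 (1R,2S,3S,4R)-2-acetoxy-2,4-dimethyl-3-(3-methylbut-2-en-1-yl)-4-(2-oxoethyl)cyclohexyl (2Z)-2-methylbut-2-enoate
Product: 19 (1S,2R,4aR,7R,8aS)-1-acetoxy-1,4a-dimethyl-6-oxo-7-(propan-2-yl)decahydronaphthalen-2-yl (2Z)-2-methylbut-2-enoate (CNP0322180.1), via C7 epimer 18 (not isolated)
Conditions: (n-Bu4N)4[W10O32] (2 mol%), MeCN (0.01 M, degassed), 390 nm LEDs, 25 °C; then DBU (0.3 equiv), PhMe, 40 °C
Reagents that add atoms: none
Why: Proposed new method: decatungstate hydrogen-atom-transfer photocatalysis abstracts the aldehydic hydrogen, the nucleophilic acyl radical closes ring B by 6-exo-trig attack on C7 of the prenyl group through a chair transition state (axial arm on C10, equatorial prenyl on C5, so the ring fusion is cis by construction and the isopropyl group equatorial), the tertiary radical takes hydrogen back from the reduced polyoxometalate, and DBU then secures the thermodynamic equatorial 7β epimer; the closest known reactions are the thiol-catalysed radical-chain cyclisation of citronellal to menthone and decatungstate-photocatalysed hydroacylation of alkenes by aldehydes, thiols being avoided here because thiyl radicals would isomerise the angelate.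

**Compound list**

1 | 3-methylcyclohex-2-en-1-one | CC1=CC(=O)CCC1 | starting material
2 | ethynyl(trimethyl)silane | C#C[Si](C)(C)C | starting material
3 | 1-bromo-3-methylbut-2-ene (prenyl bromide) | CC(C)=CCBr | starting material
4 | bis(2-methylpropyl)[(trimethylsilyl)ethynyl]alumane | CC(C)C[Al](CC(C)C)C#C[Si](C)(C)C | intermediate
5 | bis(2-methylpropyl)aluminium (3S)-3-methyl-3-[(trimethylsilyl)ethynyl]cyclohex-1-en-1-olate | C[C@]1(C#C[Si](C)(C)C)CCCC(O[Al](CC(C)C)CC(C)C)=C1 | intermediate
6 | lithium methylbis(2-methylpropyl){[(3S)-3-methyl-3-[(trimethylsilyl)ethynyl]cyclohex-1-en-1-yl]oxy}aluminate | [Li+].C[Al-](CC(C)C)(CC(C)C)OC1=C[C@@](C)(C#C[Si](C)(C)C)CCC1 | intermediate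
7 | (2R,3S)-3-methyl-2-(3-methylbut-2-en-1-yl)-3-[(trimethylsilyl)ethynyl]cyclohexan-1-one (prenyl trans to alkyne) | O=C1CCC[C@](C)(C#C[Si](C)(C)C)[C@H]1CC=C(C)C | intermediate
8 | (2S,3S)-3-methyl-2-(3-methylbut-2-en-1-yl)-3-[(trimethylsilyl)ethynyl]cyclohexan-1-one (prenyl cis to alkyne) | O=C1CCC[C@](C)(C#C[Si](C)(C)C)[C@@H]1CC=C(C)C | intermediate
9 | lithium (5S,6S)-5-methyl-6-(3-methylbut-2-en-1-yl)-5-[(trimethylsilyl)ethynyl]cyclohex-1-en-1-olate | [Li]OC1=CCC[C@](C)(C#C[Si](C)(C)C)[C@@H]1CC=C(C)C | intermediate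
10 | (2S,3S,6S)-6-bromo-3-methyl-2-(3-methylbut-2-en-1-yl)-3-[(trimethylsilyl)ethynyl]cyclohexan-1-one (axial 3β-bromide) | Br[C@H]1CC[C@](C)(C#C[Si](C)(C)C)[C@H](CC=C(C)C)C1=O | intermediate
11 | (2Z)-2-methylbut-2-enoic acid (angelic acid) | C/C=C(/C)C(=O)O | starting material
12 | cesium (2Z)-2-methylbut-2-enoate | C/C=C(/C)C(=O)[O-].[Cs+] | intermediate
13 | (1R,3S,4S)-4-methyl-3-(3-methylbut-2-en-1-yl)-2-oxo-4-[(trimethylsilyl)ethynyl]cyclohexyl (2Z)-2-methylbut-2-enoate | C/C=C(/C)C(=O)O[C@@H]1CC[C@](C)(C#C[Si](C)(C)C)[C@H](CC=C(C)C)C1=O | intermediate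
14 | dichlorocerium alkoxide of the 4α tertiary alcohol (precursor of 15) | C/C=C(/C)C(=O)O[C@@H]1CC[C@](C)(C#C[Si](C)(C)C)[C@H](CC=C(C)C)[C@]1(C)O[Ce](Cl)Cl | intermediate
15 | (1R,2S,3S,4S)-2-acetoxy-2,4-dimethyl-3-(3-methylbut-2-en-1-yl)-4-[(trimethylsilyl)ethynyl]cyclohexyl (2Z)-2-methylbut-2-enoate | C/C=C(/C)C(=O)O[C@@H]1CC[C@](C)(C#C[Si](C)(C)C)[C@H](CC=C(C)C)[C@]1(C)OC(C)=O | intermediate
16 | (1R,2S,3S,4S)-2-acetoxy-4-ethynyl-2,4-dimethyl-3-(3-methylbut-2-en-1-yl)cyclohexyl (2Z)-2-methylbut-2-enoate | C/C=C(/C)C(=O)O[C@@H]1CC[C@](C)(C#C)[C@H](CC=C(C)C)[C@]1(C)OC(C)=O | intermediate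
17 | (1R,2S,3S,4R)-2-acetoxy-2,4-dimethyl-3-(3-methylbut-2-en-1-yl)-4-(2-oxoethyl)cyclohexyl (2Z)-2-methylbut-2-enoate | C/C=C(/C)C(=O)O[C@@H]1CC[C@](C)(CC=O)[C@H](CC=C(C)C)[C@]1(C)OC(C)=O | intermediate
18 | (1S,2R,4aR,7S,8aS)-1-acetoxy-1,4a-dimethyl-6-oxo-7-(propan-2-yl)decahydronaphthalen-2-yl (2Z)-2-methylbut-2-enoate (C7 epimer) | C/C=C(/C)C(=O)O[C@@H]1CC[C@]2(C)CC(=O)[C@H](C(C)C)C[C@@H]2[C@]1(C)OC(C)=O | intermediate
19 | (1S,2R,4aR,7R,8aS)-1-acetoxy-1,4a-dimethyl-6-oxo-7-(propan-2-yl)decahydronaphthalen-2-yl (2Z)-2-methylbut-2-enoate | C/C=C(/C)C(=O)O[C@@H]1CC[C@]2(C)CC(=O)[C@@H](C(C)C)C[C@@H]2[C@]1(C)OC(C)=O | target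

**Step count and risk**

Total steps: 7. Longest linear sequence: 7 (from 1).

Stereocentres: C10 is set in step 1 (catalyst), C5 in step 1 (thermodynamic), C3 in steps 2 and 3 (axial bromination, then inversion), C4 in step 4 (equatorial attack), C7 in step 7 (chair closure, then equilibration).

The three steps most likely to fail:

Step 7 (key radical ring closure). The back hydrogen transfer to the tertiary alkyl radical may be slow, and allylic hydrogen abstraction on the prenyl group may compete. The fallback sets out from 17 and comes back at 19 by a polar closure of the same C7–C8 bond. A Me2AlCl-promoted intramolecular carbonyl-ene reaction (CH2Cl2, −78 °C) gives the isopulegol-type (1S,2R,4aR,6S,7R,8aS)-1-acetoxy-6-hydroxy-1,4a-dimethyl-7-(prop-1-en-2-yl)decahydronaphthalen-2-yl (2Z)-2-methylbut-2-enoate F5. Chemoselective hydrogenation of its 1,1-disubstituted alkene (H2, RhCl(PPh3)3, benzene; the conjugated trisubstituted angelate is left alone) gives the saturated alcohol (1S,2R,4aR,6S,7R,8aS)-1-acetoxy-6-hydroxy-1,4a-dimethyl-7-(propan-2-yl)decahydronaphthalen-2-yl (2Z)-2-methylbut-2-enoate F6. Dess–Martin oxidation, followed by the DBU equilibration of step 7 if needed, then gives 19.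

Step 1 (three-component coupling and C5 control). C-alkylation of the hindered aluminate enolate next to the new quaternary carbon may be poor, and the equilibrium ratio is only about 4:1. The fallback sets out from enolate 5 and comes back at 8. The enolate is trapped with Me3SiOTf and the silyl enol ether trimethyl({(3S)-3-methyl-3-[(trimethylsilyl)ethynyl]cyclohex-1-en-1-yl}oxy)silane F1 is isolated. It is then prenylated by a cationic route (3, ZnBr2 cat., CH2Cl2, SN1-type attack of the enol ether on the allyl cation at its primary terminus), which is less sensitive to hindrance than the enolate SN2 reaction. The resulting 7/8 mixture is equilibrated with DBU as before to 8.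

Step 4 (methyl addition next to the angelate, in situ acetylation). The risks are angelate migration to the new tertiary alkoxide, incomplete acetylation, and erosion of facial selectivity. The fallback sets out from 10 and comes back at 15 by a diol-first order of events. Displacement of the bromide with CsOAc (DMF) gives (1R,3S,4S)-4-methyl-3-(3-methylbut-2-en-1-yl)-2-oxo-4-[(trimethylsilyl)ethynyl]cyclohexyl acetate F2. Excess MeMgBr with CeCl3 (THF, −78 → 0 °C) adds to the ketone and removes the acetyl group to give (1S,2R,5S,6S)-1,5-dimethyl-6-(3-methylbut-2-en-1-yl)-5-[(trimethylsilyl)ethynyl]cyclohexane-1,2-diol F3. Selective acylation of the secondary hydroxyl with 11 (2,4,6-trichlorobenzoyl chloride, Et3N, then DMAP, PhMe) gives (1R,2S,3S,4S)-2-hydroxy-2,4-dimethyl-3-(3-methylbut-2-en-1-yl)-4-[(trimethylsilyl)ethynyl]cyclohexyl (2Z)-2-methylbut-2-enoate F4. Acetylation of the tertiary hydroxyl under acid catalysis (Ac2O, Sc(OTf)3 cat., MeCN, −20 °C) then gives 15.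

**Further compounds**

F1 | step 1 | trimethyl({(3S)-3-methyl-3-[(trimethylsilyl)ethynyl]cyclohex-1-en-1-yl}oxy)silane | C[C@]1(C#C[Si](C)(C)C)CCCC(O[Si](C)(C)C)=C1
F2 | step 4 | (1R,3S,4S)-4-methyl-3-(3-methylbut-2-en-1-yl)-2-oxo-4-[(trimethylsilyl)ethynyl]cyclohexyl acetate | CC(=O)O[C@@H]1CC[C@](C)(C#C[Si](C)(C)C)[C@H](CC=C(C)C)C1=O
F3 | step 4 | (1S,2R,5S,6S)-1,5-dimethyl-6-(3-methylbut-2-en-1-yl)-5-[(trimethylsilyl)ethynyl]cyclohexane-1,2-diol | O[C@@H]1CC[C@](C)(C#C[Si](C)(C)C)[C@H](CC=C(C)C)[C@]1(C)O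
F4 | step 4 | (1R,2S,3S,4S)-2-hydroxy-2,4-dimethyl-3-(3-methylbut-2-en-1-yl)-4-[(trimethylsilyl)ethynyl]cyclohexyl (2Z)-2-methylbut-2-enoate | C/C=C(/C)C(=O)O[C@@H]1CC[C@](C)(C#C[Si](C)(C)C)[C@H](CC=C(C)C)[C@]1(C)O
F5 | step 7 | (1S,2R,4aR,6S,7R,8aS)-1-acetoxy-6-hydroxy-1,4a-dimethyl-7-(prop-1-en-2-yl)decahydronaphthalen-2-yl (2Z)-2-methylbut-2-enoate | C/C=C(/C)C(=O)O[C@@H]1CC[C@]2(C)C[C@H](O)[C@@H](C(C)=C)C[C@@H]2[C@]1(C)OC(C)=O
F6 | step 7 | (1S,2R,4aR,6S,7R,8aS)-1-acetoxy-6-hydroxy-1,4a-dimethyl-7-(propan-2-yl)decahydronaphthalen-2-yl (2Z)-2-methylbut-2-enoate | C/C=C(/C)C(=O)O[C@@H]1CC[C@]2(C)C[C@H](O)[C@@H](C(C)C)C[C@@H]2[C@]1(C)OC(C)=O
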